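(The earlier runs and the new flask come from a simulation for substances that don't exist; noise was put on by code.)

In a closed, stirred vessel at constant volume and temperature, substrate turns into target, and we want to know what the flask holds at the end of its time.

| setting | north | south | flask |
|---|---|---|---|
| substrate | 0.50 M | 0.75 M | 0.50 M |
| remark | the very flask that is asked about, followed so far | run made earlier |  |
| time |  |  | 1.0 h |

| run | time / min | target / % |
|---|---|---|
| north | 1.00 | 60.9 |
| north | 2.00 | 82.7 |
| north | 5.00 | 95.2 |
| north | 12.0 | 97.0 |
| south | 15.0 | 97.1 |
| south | 30.0 | 96.3 |
| south | 50.0 | 97.0 |
| south | 60.0 | 98.8 |

(scatter of a reading: 1 percentage point)

- percent here means substrate units held: one idle adduct counts as two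
- what is said of target includes crystals and idle adduct
- crystals is a solid; its amount is given per volume of the solution
- the analysis behind the earlier runs scatters by 1 percentage point, standard deviation
- steps thought possible: substrate <-> target; crystals <-> target; substrate + target <-> idle adduct; target <-> isomer of the product
- in an amount of target, one idle adduct counts as one target
- the reaction counts as stopped when no species that holds the substrate changes by six tenths of a point or more over the second half of the time

- why nothing more happens at 1.0 h, or that something still does (forward and back rates have come level / all of the substrate has reacted / it is still moving)
- target at 1.0 h, in percent of the substrate charged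

How fast does the north run, which is this very flask, close its gap? Measured from its last reading, 97.0%, the gap is 36 percentage points at 1.00 min and 14 points at 2.00 min. Its halving time, an apparent first-order half-life, is therefore 0.749 min. The time 1.0 h holds 80.2 of these: this is our turnover count, the number of halving times in the time. With a halving time so much shorter than the time, we expect the approach to end early in the flask.

Does anything drain away afterwards? The south run does not fall: from 15.0 min to 60.0 min it changes by 1.7 points, upward, with a scatter of 1 point.

Where does it rest? The south mean is 97.3%, which is 2.7 points short of complete, more than the scatter. So we expect a balance near that level, not spent substrate.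

The forecast says forward and back rates have come level, with target at 97.2%, and sees “no visible leak to the isomer”.

The flask gives: forward and back rates have come level, with target at 96.3% at 1.0 h.

    substrate ⇌ target (K = 0.400, k = 0.0230 /s)
    crystals ⇌ target, rate k2*(cs2 - [target]) while solid is left; crystals form when [target] > cs2 (solubility = 5.50 mM, k = 1.50 /s)
    substrate + target ⇌ idle adduct, settled at all times (K = 45.0 /M)
    target ⇌ isomer of the product (K = 0.260, k = 0.0410 /s)

The flask had made nearly all of its conversion by 2.75 min, which is 3.67 halving times out of the 80.2 counted for 1.0 h. Over the second half of its time the flask moves by 0 points. The neighbour flask left until 4.0 h counts 321 halving times and holds target at 96.3%.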